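## Retrosynthetic overview

1. Ring B (the cyclohexenone) is numbered C1 (C=O), C2 (=CH), C3 (=C–OMe), C4 (methyl aryl ketal), C5 (CH2), C6 (CH–allyl). Ring A is the aryl ring.
2. Enabling feature: C1(=O)–C2H=C3(OMe)–C4(OMe)(OAr) of ring B is an unbroken acyl / enol ether / ketal chain. This chain is the opened form of a squarate-derived cyclobutenone (temporary ring C), electrophilic at C1 and, as a dienolate, nucleophilic at C4. C6 lies α to the C1 ketone, so an ester placed there activates C5=C6 and later leaves as CO2.
3. Key disconnection: C4–C5 and C6–C1 together, by a carbene-catalysed ring-opening formal [4+2] of the racemic cyclobutenone with a 2-allylacrylate (enantioconvergent, sets C4).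
4. Last step: fluoride-triggered loss of the 2-(trimethylsilyl)ethyl ester with kinetic protonation sets C6. The cyclobutenone comes from dimethyl squarate (reduction, transposing ketalisation) and 2-allyl-4,5-dimethoxyphenol (O-allylation, Claisen rearrangement).
5. Ring order: rings A and C are bought; ring C is opened and ring B is closed in the same operation.

Key step: step 7

Assumption: the sense of induction of the aminoindanol-derived carbene on this new dipole cannot be taken from precedent. Both mirror images of the catalyst are equally available, and whichever is shown by correlation to deliver the drawn enantiomer of 11 is to be used.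

## Route

Step 1
Reactants: 1 3,4-dimethoxyphenol
Product: 2 4-(allyloxy)-1,2-dimethoxybenzene
Conditions: allyl bromide, K2CO3, acetone, reflux
Reagents that add atoms: allyl bromide, C=CCBr
Why: Williamson ether synthesis, in which the phenoxide displaces bromide from the unhindered allylic halide by SN2; no stereocentre is formed.

Step 2
Reactants: 2 4-(allyloxy)-1,2-dimethoxybenzene
Product: 3 2-allyl-4,5-dimethoxyphenol
Conditions: N,N-diethylaniline, 200 °C
Reagents that add atoms: none
Why: Aromatic Claisen rearrangement ([3,3]-sigmatropic shift, then tautomerisation) should deliver the allyl group to the ortho carbon remote from the methoxy groups, because the other ortho carbon is flanked by a methoxy group.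

Step 3
Reactants: 4 dimethyl squarate (3,4-dimethoxycyclobut-3-ene-1,2-dione)
Product: 5 rac-4-hydroxy-2,3-dimethoxycyclobut-2-en-1-one
Conditions: LiAlH(OtBu)3 (1.1 equiv), THF, −78 → −20 °C; then H2O
Reagents that add atoms: none
Why: Chemoselective 1,2-reduction of one of the two equivalent squarate carbonyls by a bulky aluminium hydride should stop at the ketol, since the remaining carbonyl is a deactivated vinylogous ester; the racemic carbinol centre is lost in step 4.

Step 4
Reactants: 3 2-allyl-4,5-dimethoxyphenol; 5 rac-4-hydroxy-2,3-dimethoxycyclobut-2-en-1-one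
Product: 6 rac-4-(2-allyl-4,5-dimethoxyphenoxy)-3,4-dimethoxycyclobut-2-en-1-one
Conditions: BF3·OEt2 (10 mol %), 4 Å MS, CH2Cl2, −40 °C; Et3N quench
Reagents that add atoms: none
Why: Lewis-acid ionisation of the ketol hydroxyl gives a methoxy-stabilised cyclobutenyl cation that O-nucleophiles capture at the methoxy-bearing terminus with allylic transposition (the established conversion of 4-hydroxy-2,3-dialkoxycyclobutenones into cyclobutenedione monoketals, driven by the vinylogous ester formed); the ketal centre is racemic, which does not matter because step 7 planarises it.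

Step 5
Reactants: 7 ethyl 2-(bromomethyl)acrylate
Product: 8 ethyl 2-methylenepent-4-enoate
Conditions: vinylmagnesium bromide, CuI (10 mol %), THF, −78 → −20 °C
Reagents that add atoms: vinylmagnesium bromide, C=C[Mg]Br
Why: Copper-catalysed allylic substitution of a 2-(bromomethyl)acrylate with a Grignard reagent; SN2 and SN2' attack give the same skipped diene ester.

Step 6
Reactants: 8 ethyl 2-methylenepent-4-enoate
Product: 9 2-(trimethylsilyl)ethyl 2-methylenepent-4-enoate
Conditions: 2-(trimethylsilyl)ethanol (3 equiv), Ti(OiPr)4 (10 mol %), toluene, 90 °C, removal of EtOH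
Reagents that add atoms: 2-(trimethylsilyl)ethanol, C[Si](C)(C)CCO
Why: Titanate-catalysed transesterification under neutral conditions, driven by removal of ethanol, exchanges the ethyl group for the fluoride-labile 2-(trimethylsilyl)ethyl group without touching the diene.

Step 7
Reactants: 6 rac-4-(2-allyl-4,5-dimethoxyphenoxy)-3,4-dimethoxycyclobut-2-en-1-one; 9 2-(trimethylsilyl)ethyl 2-methylenepent-4-enoate
Product: 11 2-(trimethylsilyl)ethyl (1S,5R)-1-allyl-5-(2-allyl-4,5-dimethoxyphenoxy)-4,5-dimethoxy-2-oxocyclohex-3-ene-1-carboxylate, via azolium dienolate 10 (not isolated)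
Conditions: cis-2-mesityl-5a,10b-dihydro-4H,6H-indeno[2,1-b][1,2,4]triazolo[4,3-d][1,4]oxazin-2-ium tetrafluoroborate (15 mol %, the enantiomer that gives (1S,5R)-11), Cs2CO3 (15 mol %), LiCl (0.5 equiv), 9 (3 equiv), 4 Å MS, THF, 30 °C
Reagents that add atoms: none
Why: Proposed new method: the chiral triazolylidene adds to the strained C1 carbonyl of 6, the resulting alkoxide breaks the C1–C4 bond of ring C with release of ring strain (no free vinylketene at 30 °C), both enantiomers of 6 thereby converge on the planar azolium dienolate 10, its C4 terminus adds to the CH2 end of acrylate 9, and the ester enolate so formed acylates at C1 and expels the carbene. The closest known reaction type is the carbene- or phosphine-triggered C–C cleavage of cyclobutenones to 1,4-dipoles followed by formal [4+2] annulation with sulfonyl imines or alkylidene malononitriles; new are the doubly oxygenated C4 terminus and the singly activated, α-branched acrylate. Ring B closes by an intermolecular vinylogous Michael addition (C4–C5) and then a 6-exo-trig Dieckmann-type C-acylation (C6–C1), the alternative O-acylation being an unfavourable eight-membered closure. C4 is controlled by the catalyst: the C3=C4 isomers of 10 interconvert by reversible ring closure, the U-shaped isomer with the small methoxy group inside and the aryloxy group outside reacts, and the indane wall of the carbene leaves only one of its faces open to 9. C6 is controlled by the endo approach of the ester carbonyl under the azolium cation (bridged by Li+), which places the ester cis to the aryloxy group, and this centre is erased again in step 8. The step needs chemo- and regioselectivity among the alkenes present, and polarity secures both: only the ester-bearing C=C of 9 accepts an enolate, only its CH2 carbon is electrophilic, and the two unactivated allyl groups, among them the ortho-allyl group of ring A that would capture a free vinylketene or a metallacycle intramolecularly, are left alone.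

Step 8
Reactants: 11 2-(trimethylsilyl)ethyl (1S,5R)-1-allyl-5-(2-allyl-4,5-dimethoxyphenoxy)-4,5-dimethoxy-2-oxocyclohex-3-ene-1-carboxylate
Product: 14 (4R,6S)-6-allyl-4-(2-allyl-4,5-dimethoxyphenoxy)-3,4-dimethoxycyclohex-2-en-1-one, via ammonium keto carboxylate 12 (not isolated), via ammonium dienolate 13 (not isolated)
Conditions: tetrabutylammonium difluorotriphenylsilicate Bu4N[Ph3SiF2] (1.2 equiv), 2,6-di-tert-butyl-4-methylphenol (2 equiv, present from the start), THF, 0 → 23 °C; pH 7 work-up, Et3N-deactivated silica
Reagents that add atoms: none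
Why: Fluoride-induced dealkoxycarbonylation of a 2-(trimethylsilyl)ethyl β-keto ester, in which fluoride attacks silicon with loss of ethylene, the naked carboxylate 12 loses CO2, and the cross-conjugated enolate 13 is at once protonated at C6 by the hindered phenol from the face opposite the pseudoaxial aryloxy group on C4 (axial because of allylic strain with the C3 methoxy group and π→σ* overlap), which places the allyl group cis to the aryloxy group (6S), while the weakly basic phenolate should not epimerise the product.

## Compound list

1 | 3,4-dimethoxyphenol | COc1ccc(O)cc1OC | starting material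
2 | 4-(allyloxy)-1,2-dimethoxybenzene | C=CCOc1ccc(OC)c(OC)c1 | intermediate
3 | 2-allyl-4,5-dimethoxyphenol | C=CCc1cc(OC)c(OC)cc1O | intermediate
4 | dimethyl squarate (3,4-dimethoxycyclobut-3-ene-1,2-dione) | COC1=C(OC)C(=O)C1=O | starting material
5 | rac-4-hydroxy-2,3-dimethoxycyclobut-2-en-1-one | COC1=C(OC)C(O)C1=O | intermediate
6 | rac-4-(2-allyl-4,5-dimethoxyphenoxy)-3,4-dimethoxycyclobut-2-en-1-one | C=CCc1cc(OC)c(OC)cc1OC1(OC)C(OC)=CC1=O | intermediate
7 | ethyl 2-(bromomethyl)acrylate | C=C(CBr)C(=O)OCC | starting material
8 | ethyl 2-methylenepent-4-enoate | C=CCC(=C)C(=O)OCC | intermediate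
9 | 2-(trimethylsilyl)ethyl 2-methylenepent-4-enoate | C=CCC(=C)C(=O)OCC[Si](C)(C)C | intermediate
10 | azolium dienolate (carbene bound at C1 and drawn without its configuration, C4 methoxy inside, aryloxy outside; not isolated) | [O-]C(=C/C(OC)=C(\OC)Oc1cc(OC)c(OC)cc1CC=C)c1[n+](-c2c(C)cc(C)cc2C)nc2COC3Cc4ccccc4C3n12 | intermediate
11 | 2-(trimethylsilyl)ethyl (1S,5R)-1-allyl-5-(2-allyl-4,5-dimethoxyphenoxy)-4,5-dimethoxy-2-oxocyclohex-3-ene-1-carboxylate | C=CCc1cc(OC)c(OC)cc1O[C@]1(OC)C[C@](CC=C)(C(=O)OCC[Si](C)(C)C)C(=O)C=C1OC | intermediate
12 | tetrabutylammonium (1S,5R)-1-allyl-5-(2-allyl-4,5-dimethoxyphenoxy)-4,5-dimethoxy-2-oxocyclohex-3-ene-1-carboxylate (not isolated) | CCCC[N+](CCCC)(CCCC)CCCC.C=CCc1cc(OC)c(OC)cc1O[C@]1(OC)C[C@](CC=C)(C(=O)[O-])C(=O)C=C1OC | intermediate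
13 | tetrabutylammonium (R)-2-allyl-4-(2-allyl-4,5-dimethoxyphenoxy)-4,5-dimethoxycyclohexa-1,5-dien-1-olate (not isolated) | CCCC[N+](CCCC)(CCCC)CCCC.C=CCc1cc(OC)c(OC)cc1O[C@]1(OC)CC(CC=C)=C([O-])C=C1OC | intermediate
14 | (4R,6S)-6-allyl-4-(2-allyl-4,5-dimethoxyphenoxy)-3,4-dimethoxycyclohex-2-en-1-one | C=CCc1cc(OC)c(OC)cc1O[C@]1(OC)C[C@H](CC=C)C(=O)C=C1OC | target

## Step count and risks

Total step count: 8.
Longest linear sequence: 5 steps (steps 1, 2, 4, 7, 8, from 3,4-dimethoxyphenol).

**Step 7.**
- The conjugate addition to the α-branched acrylate may be too slow. The dienolate would then be consumed by protonation or by attack on unopened cyclobutenone.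
- The carbene may add to C3 with loss of methoxide.
- Control of face and of C3=C4 geometry at C4 may be incomplete.

Fallback (known chemistry), from 6 and 9 back to 11: catalytic NaOMe in MeOH at 0 °C opens ring C by alkoxide addition to C1. After protonation and equilibration this gives methyl (E)-4-(2-allyl-4,5-dimethoxyphenoxy)-3,4-dimethoxybut-2-enoate F1. γ-Deprotonation with LDA (THF, −78 °C) and addition of 9 bring about a stoichiometric Michael–Dieckmann annulation to racemic 2-(trimethylsilyl)ethyl 1-allyl-5-(2-allyl-4,5-dimethoxyphenoxy)-4,5-dimethoxy-2-oxocyclohex-3-ene-1-carboxylate F2. F2 is resolved by preparative chromatography on a chiral stationary phase to give 11.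

**Step 8.**
- Facial selectivity of the protonation at C6 may be poor.
- Later epimerisation at C6 towards the probably more stable trans isomer is possible.
- Acid- or heat-induced loss of the phenol with aromatisation of ring B is possible.

Fallback, from 8 back to 14: Ti(OiPr)4-catalysed transesterification with allyl alcohol gives allyl 2-methylenepent-4-enoate F3. Annulation with 6 under the conditions of step 7 gives allyl (1S,5R)-1-allyl-5-(2-allyl-4,5-dimethoxyphenoxy)-4,5-dimethoxy-2-oxocyclohex-3-ene-1-carboxylate F4. Pd2(dba)3 with one enantiomer of 4-tert-butyl-2-[2-(diphenylphosphino)phenyl]-4,5-dihydrooxazole, and 2,2-dimethyl-1,3-dioxane-4,6-dione as proton donor (THF, 23 °C), then effects a decarboxylative protonation through a chiral palladium enolate. The ligand, and not only the substrate, then decides the face at C6, and the product is 14.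

**Step 4.**
- The ketal may be hydrolysed by the water released.
- The alkoxy groups may exchange through re-ionisation.
- The cation may C-alkylate the electron-rich arene.

Fallback, from 5 and 3 back to 6: acetylation of 5 (Ac2O, pyridine, 0 °C) gives 2,3-dimethoxy-4-oxocyclobut-2-en-1-yl acetate F5. Silylation of 3 (TMSCl, imidazole, CH2Cl2) gives (2-allyl-4,5-dimethoxyphenoxy)trimethylsilane F6. The two are joined with TMSOTf (5 mol %) in CH2Cl2 at −78 °C. This is a water-free silyl-transfer ketalisation that gives 6.

## Further compounds

F1 | step 7 | methyl (E)-4-(2-allyl-4,5-dimethoxyphenoxy)-3,4-dimethoxybut-2-enoate (racemic) | COC(=O)/C=C(/OC)C(OC)Oc1cc(OC)c(OC)cc1CC=C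
F2 | step 7 | racemic 2-(trimethylsilyl)ethyl 1-allyl-5-(2-allyl-4,5-dimethoxyphenoxy)-4,5-dimethoxy-2-oxocyclohex-3-ene-1-carboxylate | C=CCc1cc(OC)c(OC)cc1OC1(OC)CC(CC=C)(C(=O)OCC[Si](C)(C)C)C(=O)C=C1OC
F3 | step 8 | allyl 2-methylenepent-4-enoate | C=CCOC(=O)C(=C)CC=C
F4 | step 8 | allyl (1S,5R)-1-allyl-5-(2-allyl-4,5-dimethoxyphenoxy)-4,5-dimethoxy-2-oxocyclohex-3-ene-1-carboxylate | C=CCc1cc(OC)c(OC)cc1O[C@]1(OC)C[C@](CC=C)(C(=O)OCC=C)C(=O)C=C1OC
F5 | step 4 | 2,3-dimethoxy-4-oxocyclobut-2-en-1-yl acetate (racemic) | CC(=O)OC1C(OC)=C(OC)C1=O
F6 | step 4 | (2-allyl-4,5-dimethoxyphenoxy)trimethylsilane | C=CCc1cc(OC)c(OC)cc1O[Si](C)(C)C
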